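**Retrosynthetic overview**
- The dihydropyran is the only ring that has to be built, and it is closed last by C2–O1 bond formation: the ring A hydroxyl para to the acyl group adds (oxa-Michael) to a ring B ortho-quinone methide, and the C3 centre directs 2,3-trans.
- The quinone methide comes from 2,4-diformylphloroglucinol and an (S)-α-isopropyl aldehyde that already carries ring A and is stored as its lactol.
- That aldehyde comes from phlorisovalerophenone and 2-isopropylacrolein: aryl C–H conjugate addition makes C4–C4a, and an enantioselective protonation sets C3.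
- Both benzene rings come ready-made from phloroglucinol (mono-acylation for ring A, double formylation for ring B); the enal comes from isovaleraldehyde and formaldehyde.

Assumption: the target is taken exactly as the given SMILES, the (2R,3S), 2,3-trans chroman (O1, C2 aryl, C3 isopropyl, C4 methylene); in step 4 whichever catalyst enantiomer gives the (3S) centre is used.

**Step 1**
Reactants: 1 phloroglucinol; 2 isovaleryl chloride
Product: 3 phlorisovalerophenone 1-(2,4,6-trihydroxyphenyl)-3-methylbutan-1-one
Conditions: AlCl3 (3.5 equiv), PhNO2/CH2Cl2, 0 → 50 °C; then ice/aq. HCl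
Reagents that add atoms: none
Why: Friedel–Crafts C-acylation of the very electron-rich arene stops at the mono-ketone because the AlCl3-chelated acyl group deactivates the ring.

**Step 2**
Reactants: 1 phloroglucinol
Product: 4 2,4-diformylphloroglucinol (2,4,6-trihydroxybenzene-1,3-dicarbaldehyde)
Conditions: POCl3 (2.4 equiv), DMF (2.6 equiv), EtOAc, 0 °C → rt; then H2O, rt
Reagents that add atoms: N,N-dimethylformamide CN(C)C=O; water O
Why: Double Vilsmeier–Haack formylation, in which the two iminium/formyl groups deactivate the ring enough to leave the third position free.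

**Step 3**
Reactants: 5 isovaleraldehyde
Product: 6 2-isopropylacrolein (3-methyl-2-methylidenebutanal)
Conditions: 37% aq. HCHO (1.05 equiv), pyrrolidine (10 mol%), propanoic acid (10 mol%), iPrOH, 45 °C
Reagents that add atoms: formaldehyde C=O
Why: Amine-catalysed Mannich condensation with formaldehyde followed by elimination of the amine (α-methylenation of an aldehyde) gives the 2-substituted acrolein.

**Step 4**
Reactants: 3 phlorisovalerophenone; 6 2-isopropylacrolein
Product: 8 lactol 1-[(3S)-2,5,7-trihydroxy-3-(propan-2-yl)-3,4-dihydro-2H-chromen-6-yl]-3-methylbutan-1-one (anomer mixture), via open-chain aldehyde 7 (not isolated)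
Conditions: N1,N1-diethyl-3,3-dimethylbutane-1,2-diamine (20 mol%, the enantiomer that gives the (3S)-lactol), CF3SO3H (20 mol%), EtOAc, 0 °C, 6 added over 8 h
Reagents that add atoms: none
Why: Proposed new method: an enantioselective Friedel–Crafts conjugate addition/protonation in which the chiral primary amine condenses with the α-branched enal 6 to an iminium ion, a free ring position of acylphloroglucinol 3 adds to the unsubstituted β-CH2 to give an enamine, and the protonated NEt2 arm of the catalyst delivers the proton to one face of the enamine α-carbon, which sets C3 as (S); hydrolysis gives aldehyde 7, whose immediate hemiacetalisation to lactol 8 takes it out of the enamine manifold and so protects the new centre; the closest known reaction type is the chiral primary–tertiary diamine-catalysed Friedel–Crafts alkylation/enantioselective protonation of α-substituted acroleins with indoles, which has not been shown for phloroglucinol C-nucleophiles or with lactol capture.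

**Step 5**
Reactants: 8 lactol; 4 2,4-diformylphloroglucinol
Product: 11 5-[(2R,3S)-5,7-dihydroxy-6-(3-methylbutanoyl)-3-(propan-2-yl)-3,4-dihydro-2H-chromen-2-yl]-2,4,6-trihydroxybenzene-1,3-dicarbaldehyde (CNP0551232.1), via benzylic alcohol adduct 9 (not isolated), via ring B ortho-quinone methide 10 (not isolated)
Conditions: CH3CO2Na (0.3 equiv), CH3CO2H, 55 °C, 8 added over 6 h
Reagents that add atoms: none
Why: Lactol 8 reacts through its open-chain aldehyde tautomer, which hydroxyalkylates the free position of 4 (Knoevenagel-type) to give 9, loss of water gives ortho-quinone methide 10, and reversible intramolecular oxa-Michael addition of the ring A hydroxyl para to the acyl group (the most acidic one, not held in the ketone hydrogen bond) forms the C2–O1 bond and the pyran ring through a chair-like transition state with the C2 aryl and C3 isopropyl groups equatorial, so the fixed (3S) centre gives (2R) (2,3-trans); the amine-free buffer avoids enamine epimerisation at C3 and imine formation at the formyl groups.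

**Compound list**
1 | phloroglucinol (benzene-1,3,5-triol) | Oc1cc(O)cc(O)c1 | starting material
2 | isovaleryl chloride (3-methylbutanoyl chloride) | CC(C)CC(=O)Cl | starting material
3 | phlorisovalerophenone, 1-(2,4,6-trihydroxyphenyl)-3-methylbutan-1-one | CC(C)CC(=O)c1c(O)cc(O)cc1O | intermediate
4 | 2,4-diformylphloroglucinol, 2,4,6-trihydroxybenzene-1,3-dicarbaldehyde | O=Cc1c(O)cc(O)c(C=O)c1O | intermediate
5 | isovaleraldehyde (3-methylbutanal) | CC(C)CC=O | starting material
6 | 2-isopropylacrolein (3-methyl-2-methylidenebutanal) | CC(C)C(=C)C=O | intermediate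
7 | (2S)-3-methyl-2-{[2,4,6-trihydroxy-3-(3-methylbutanoyl)phenyl]methyl}butanal (open form of 8, not isolated) | CC(C)CC(=O)c1c(O)cc(O)c(C[C@@H](C(C)C)C=O)c1O | intermediate
8 | 1-[(3S)-2,5,7-trihydroxy-3-(propan-2-yl)-3,4-dihydro-2H-chromen-6-yl]-3-methylbutan-1-one (lactol, anomer mixture) | CC(C)CC(=O)c1c(O)cc2c(c1O)C[C@@H](C(C)C)C(O)O2 | intermediate
9 | 2,4,6-trihydroxy-5-[(2S)-1-hydroxy-3-methyl-2-{[2,4,6-trihydroxy-3-(3-methylbutanoyl)phenyl]methyl}butyl]benzene-1,3-dicarbaldehyde (both carbinol epimers, not isolated) | CC(C)CC(=O)c1c(O)cc(O)c(C[C@@H](C(C)C)C(O)c2c(O)c(C=O)c(O)c(C=O)c2O)c1O | intermediate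
10 | 2,4-dihydroxy-6-oxo-5-[(2S)-3-methyl-2-{[2,4,6-trihydroxy-3-(3-methylbutanoyl)phenyl]methyl}butylidene]cyclohexa-1,3-diene-1,3-dicarbaldehyde (ring B ortho-quinone methide, not isolated) | CC(C)CC(=O)c1c(O)cc(O)c(C[C@@H](C(C)C)C=C2C(=O)C(C=O)=C(O)C(C=O)=C2O)c1O | intermediate
11 | 5-[(2R,3S)-5,7-dihydroxy-6-(3-methylbutanoyl)-3-(propan-2-yl)-3,4-dihydro-2H-chromen-2-yl]-2,4,6-trihydroxybenzene-1,3-dicarbaldehyde (2,3-trans) | CC(C)CC(=O)c1c(O)cc2c(c1O)C[C@@H](C(C)C)[C@H](c1c(O)c(C=O)c(O)c(C=O)c1O)O2 | target

**Step count**
Total steps: 5. Longest linear sequence: 3 steps (1 → 3 → 8 → 11; steps 1, 4, 5). No protecting groups.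

**Three steps most likely to fail**

Step 4 (the proposed new step). The risks are:
- a racemic background addition;
- 1,2-addition at the iminium carbon, which would lead on to a 2H-chromene;
- double alkylation of 3, which the slow addition of 6 is meant to suppress by keeping 3 in excess over 6 in the flask;
- modest selectivity in protonating an enamine that carries a bulky isopropyl group.

The fallback uses known chemistry and replaces asymmetric catalysis by resolution. It sets out from 3 and 6: the same Michael addition/hemiacetalisation is run with an achiral amine salt (ethane-1,2-diammonium diacetate, EtOAc, rt) to give the racemic lactol 1-[2,5,7-trihydroxy-3-(propan-2-yl)-3,4-dihydro-2H-chromen-6-yl]-3-methylbutan-1-one F1. F1 is condensed with 4 under the step 5 conditions to give the racemic 2,3-trans chroman 5-[5,7-dihydroxy-6-(3-methylbutanoyl)-3-(propan-2-yl)-3,4-dihydro-2H-chromen-2-yl]-2,4,6-trihydroxybenzene-1,3-dicarbaldehyde F2. The enantiomers are separated by preparative chiral supercritical-fluid chromatography (amylose tris(3,5-dimethylphenylcarbamate) phase, CO2/MeOH); the (2R,3S) enantiomer is 11, where the fallback rejoins the route.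

Step 5. The risks are:
- partial epimerisation of the aldehyde α-centre (C3) before the condensation;
- dehydration of the lactol to the 4H-chromene, or tautomerisation of quinone methide 10 to the styrene, either of which erases C3;
- closure through the ring A hydroxyl ortho to the acyl group (the angular 8-acyl isomer);
- self-condensation of 8 through its free ring A position, which the slow addition of 8 is meant to suppress by keeping 4 in excess in the flask.

The fallback closes the pyran by cycloaddition instead and never passes through an epimerisable aldehyde. It sets out from 4 and 3: 4 is condensed with isovaleraldehyde 5 (CH3CO2Na, CH3CO2H, 80 °C; the quinone methide tautomerises) to the styrene 2,4,6-trihydroxy-5-[(1E)-3-methylbut-1-en-1-yl]benzene-1,3-dicarbaldehyde F3. The ring A ortho-quinone methide 3,5-dihydroxy-6-methylidene-4-(3-methylbutanoyl)cyclohexa-2,4-dien-1-one F4 is generated in the flask from 3 and paraformaldehyde and trapped by F3 in an oxa-[4+2] cycloaddition under a chiral phosphoric acid ((R)-3,3'-bis(2,4,6-triisopropylphenyl)-1,1'-binaphthalene-2,2'-diyl hydrogen phosphate, toluene, 0 °C → rt). The methylene terminus bonds to the isopropyl-bearing alkene carbon and the oxygen to the benzylic carbon, and the E-alkene gives the 2,3-trans chroman 11 directly, where the fallback rejoins the route.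

Step 2. The risks are a mixture of mono-, di- and triformylated phloroglucinols and a difficult purification of the very polar, acidic product. The fallback formylates the protected arene and then deprotects. It sets out from 1: methylation (Me2SO4, K2CO3, acetone, reflux) gives 1,3,5-trimethoxybenzene F5. Double Rieche formylation (Cl2CHOCH3, TiCl4, CH2Cl2, 0 °C) gives 2,4,6-trimethoxybenzene-1,3-dicarbaldehyde F6. Demethylation (BBr3, CH2Cl2, −78 °C → rt) gives 4, where the fallback rejoins the route.

**Further compounds**
F1 | step 4 | racemic lactol 1-[2,5,7-trihydroxy-3-(propan-2-yl)-3,4-dihydro-2H-chromen-6-yl]-3-methylbutan-1-one | CC(C)CC(=O)c1c(O)cc2c(c1O)CC(C(C)C)C(O)O2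
F2 | step 4 | racemic 2,3-trans chroman (1:1 mixture of 11 and its enantiomer) | CC(C)CC(=O)c1c(O)cc2c(c1O)C[C@@H](C(C)C)[C@H](c1c(O)c(C=O)c(O)c(C=O)c1O)O2.CC(C)CC(=O)c1c(O)cc2c(c1O)C[C@H](C(C)C)[C@@H](c1c(O)c(C=O)c(O)c(C=O)c1O)O2
F3 | step 5 | 2,4,6-trihydroxy-5-[(1E)-3-methylbut-1-en-1-yl]benzene-1,3-dicarbaldehyde | CC(C)/C=C/c1c(O)c(C=O)c(O)c(C=O)c1O
F4 | step 5 | 3,5-dihydroxy-6-methylidene-4-(3-methylbutanoyl)cyclohexa-2,4-dien-1-one (ring A ortho-quinone methide, made in the flask) | CC(C)CC(=O)C1=C(O)C(=C)C(=O)C=C1O
F5 | step 2 | 1,3,5-trimethoxybenzene | COc1cc(OC)cc(OC)c1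
F6 | step 2 | 2,4,6-trimethoxybenzene-1,3-dicarbaldehyde | COc1cc(OC)c(C=O)c(OC)c1C=O
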